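**Retrosynthetic overview**
1. Target 25 comes from hydrogenolysis of heptabenzyl ether 24; the lower pyran ring (O1''–C2'') is closed last, by Mitsunobu inversion in phenol 23.
2. The C2''–aryl bond comes from chelation-controlled addition of the aryl-magnesium made from bromide 12 to the (S)-2-benzyloxy aldehyde 19 (from 3-(benzyloxy)phenol 3 and methyl (S)-glycidate 15).
3. The strategy rests on the upper pyran ring (O1, C2, C3, C4, C4a, C8a): three contiguous all-trans centres C2 (4-hydroxyphenyl), C3 (OH) and C4 (catechol ring) beside the phenolic O1. Cutting O1–C2 and C3–C4 gives ortho-quinone methide 9 (O1, C8a, C4a, C4) and the E-alkene C2=C3 of styrylboronate 8, with boron at C3 standing for the hydroxyl.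
4. 9 is released from benzhydrol 5 (from bromoaldehyde 2 and phenol 3); 8 comes from alkyne 6 and pinacolborane 7.
5. Ring order: upper pyran ring first (step 4), lower pyran ring second (step 14).

Key step: step 4

Assumption: the sense of induction of the acid catalyst cannot be assigned in advance; the enantiomer that delivers (2S,3S,4S)-10 is fixed in a pilot run, and the route is written for it.

**Route**

Step 1
Reactants: 1 3,4-bis(benzyloxy)benzaldehyde
Product: 2 4,5-bis(benzyloxy)-2-bromobenzaldehyde
Conditions: Br2 (1.1 equiv), NaOAc, AcOH, rt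
Reagents that add atoms: bromine, BrBr
Why: Electrophilic aromatic bromination goes to C6 (para to the 3-benzyloxy group, ortho to the formyl group), the most activated free position as in the bromination of veratraldehyde, and the acetate buffer keeps HBr away from the benzyl ethers.

Step 2
Reactants: 3 3-(benzyloxy)phenol; 2 4,5-bis(benzyloxy)-2-bromobenzaldehyde
Product: 5 5-(benzyloxy)-2-{[4,5-bis(benzyloxy)-2-bromophenyl](hydroxy)methyl}phenol (racemic), via bromomagnesium 3-(benzyloxy)phenoxide 4 (not isolated)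
Conditions: EtMgBr (1.0 equiv), Et2O, 0 °C; solvent change to toluene; 2 (1.0 equiv), rt; aq. NH4Cl
Reagents that add atoms: none
Why: Casiraghi ortho-hydroxyalkylation: in toluene the magnesium phenoxide binds the aldehyde and delivers it through a six-membered transition state to the ortho carbon, the unhindered C6 (para to the benzyloxy group) being preferred over C2, and the carbinol centre may be racemic because step 4 removes it.

Step 3
Reactants: 6 1-(benzyloxy)-4-ethynylbenzene; 7 pinacolborane
Product: 8 (E)-2-[4-(benzyloxy)styryl]-4,4,5,5-tetramethyl-1,3,2-dioxaborolane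
Conditions: Cp2Zr(H)Cl (5 mol %), Et3N (10 mol %), neat, 60 °C
Reagents that add atoms: none
Why: Zirconium-catalysed hydroboration of the terminal alkyne adds H and B syn and anti-Markovnikov, which fixes the E geometry.

Step 4
Reactants: 5 5-(benzyloxy)-2-{[4,5-bis(benzyloxy)-2-bromophenyl](hydroxy)methyl}phenol; 8 (E)-2-[4-(benzyloxy)styryl]-4,4,5,5-tetramethyl-1,3,2-dioxaborolane
Product: 10 2-{(2S,3S,4S)-7-(benzyloxy)-2-[4-(benzyloxy)phenyl]-4-[4,5-bis(benzyloxy)-2-bromophenyl]chroman-3-yl}-4,4,5,5-tetramethyl-1,3,2-dioxaborolane (2,3-trans-3,4-trans), via ortho-quinone methide 9 (not isolated)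
Conditions: 3,3'-bis(2,4,6-triisopropylphenyl)-H8-BINOL N-triflylphosphoramide (10 mol %, whichever enantiomer gives the (2S,3S,4S) product), 8 (2.5 equiv), anhydrous MgSO4, CH2Cl2, −20 °C, 5 added slowly by syringe pump
Reagents that add atoms: none
Why: Proposed new method: the strong chiral acid ionises benzhydrol 5 to the E-configured ortho-quinone methide 9, which stays hydrogen-bonded to the phosphoramide anion, and the boron-bearing alkene carbon of 8 (the nucleophilic end, because the 4-benzyloxyphenyl group stabilises the positive charge that builds up on the other carbon and boron does not oppose it) bonds to the methide carbon C4 while the quinone methide oxygen closes on the benzylic carbon C2 in a concerted but asynchronous inverse-demand oxa-[4+2] that restores the aromaticity of ring A. The closest known reaction type is the chiral Brønsted-acid-catalysed [4+2] of in situ ortho-quinone methides with styrenes and β-alkylstyrenes, which gives 2,4-cis-chromans; an alkenylboronate has not been shown as the 2π partner, and the pinacol ester is kept because it does not exchange its diol and is therefore slow in the competing transfer of the alkenyl group from boron to C4. The pyran ring is closed as a six-membered ring in the [4+2] mode, O1–C2 and C3–C4 forming in the same step (in the stepwise limit a six-membered closure of the phenoxide on the 4-benzyloxybenzylic cation). C4 is set by the face of 9 left open by the chiral anion, C2 by the endo position of the 4-benzyloxyphenyl group (2,4-cis) and C3 by the E geometry of 8 (2,3-trans and 3,4-trans), which together give the all-equatorial isomer. The step needs regioselectivity (secured by the donor aryl group of 8), chemoselectivity for cycloaddition over alkylation of the electron-rich rings of 5 and 10 by 9 (secured by excess 8 and slow addition of 5) and enantioface selectivity (secured by the confined N-triflyl phosphoramide, an acid class that activates the electrophile alone, and helped by the ortho-bromine that enlarges the steric difference at the methide carbon).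

Step 5
Reactants: 10 the 3-boryl chroman
Product: 11 (2R,3S,4S)-7-(benzyloxy)-2-[4-(benzyloxy)phenyl]-4-[4,5-bis(benzyloxy)-2-bromophenyl]chroman-3-ol
Conditions: 30 % H2O2, 2 M NaOH, THF, 0 °C, short contact time
Reagents that add atoms: hydrogen peroxide, OO
Why: Oxidation of the C–B bond by hydroperoxide goes by 1,2-migration of C3 from boron to oxygen with retention, so the equatorial boryl group becomes the 3-hydroxyl trans to both aryl groups, and the low temperature guards against β-elimination of the ring oxygen.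

Step 6
Reactants: 11 the chroman-3-ol
Product: 12 (2R,3S,4S)-3,7-bis(benzyloxy)-2-[4-(benzyloxy)phenyl]-4-[4,5-bis(benzyloxy)-2-bromophenyl]chroman
Conditions: NaH, BnBr, Bu4NI (cat.), DMF, 0 °C to rt
Reagents that add atoms: benzyl bromide, BrCc1ccccc1
Why: Williamson etherification of the secondary alkoxide touches no stereocentre and leaves the aryl bromide intact.

Step 7
Reactants: 3 3-(benzyloxy)phenol
Product: 13 5-(benzyloxy)-2-iodophenol
Conditions: iodine (1.05 equiv), NaHCO3, THF/H2O, 0 °C to rt
Reagents that add atoms: iodine, [I][I]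
Why: Electrophilic iodination of the phenoxide goes ortho to the hydroxyl at C6, the position para to the benzyloxy group, as in the usual preparation of 2-iodo-5-methoxyphenol.

Step 8
Reactants: 13 5-(benzyloxy)-2-iodophenol
Product: 14 2-(allyloxy)-4-(benzyloxy)-1-iodobenzene
Conditions: allyl bromide, K2CO3, acetone, 50 °C
Reagents that add atoms: allyl bromide, C=CCBr
Why: Williamson O-allylation gives a phenol protecting group that withstands organometallic and basic steps and is removed under neutral conditions in step 13.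

Step 9
Reactants: 14 2-(allyloxy)-4-(benzyloxy)-1-iodobenzene; 15 methyl (S)-oxirane-2-carboxylate (methyl (S)-glycidate)
Product: 17 methyl (S)-3-[2-(allyloxy)-4-(benzyloxy)phenyl]-2-hydroxypropanoate, via arylmagnesium iodide 16 (not isolated)
Conditions: Mg, THF, rt; then CuBr·SMe2 (10 mol %), 15 (0.8 equiv), −40 to −20 °C; aq. NH4Cl
Reagents that add atoms: none
Why: Copper-catalysed SN2 opening of the glycidic ester by the aryl Grignard reagent at the unsubstituted C3 (the known route to 3-aryl lactates) outruns attack at the ester at low temperature, and since C2 is not touched its S configuration is carried into 17.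

Step 10
Reactants: 17 the α-hydroxy ester
Product: 18 methyl (S)-3-[2-(allyloxy)-4-(benzyloxy)phenyl]-2-(benzyloxy)propanoate
Conditions: BnBr (3 equiv), Ag2O (1.5 equiv), Et2O, rt, dark
Reagents that add atoms: benzyl bromide, BrCc1ccccc1
Why: Silver-oxide-mediated O-benzylation needs no strong base, so the α-centre of the ester cannot enolise and stays S.

Step 11
Reactants: 18 the α-benzyloxy ester
Product: 19 (S)-3-[2-(allyloxy)-4-(benzyloxy)phenyl]-2-(benzyloxy)propanal
Conditions: i-Bu2AlH (1.1 equiv), CH2Cl2, −78 °C; MeOH, aq. potassium sodium tartrate; used at once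
Reagents that add atoms: none
Why: Partial reduction of an α-alkoxy ester with i-Bu2AlH at −78 °C stops at the aldehyde oxidation level, and immediate use avoids α-epimerisation.

Step 12
Reactants: 12 the aryl bromide of the upper unit; 19 the (S)-aldehyde
Product: 22 (1S,2S)-3-[2-(allyloxy)-4-(benzyloxy)phenyl]-2-(benzyloxy)-1-{4,5-bis(benzyloxy)-2-[(2R,3S,4R)-3,7-bis(benzyloxy)-2-[4-(benzyloxy)phenyl]chroman-4-yl]phenyl}propan-1-ol, via aryllithium 20 (not isolated), via arylmagnesium bromide 21 (not isolated)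
Conditions: t-BuLi (2.0 equiv), Et2O/toluene, −78 °C; MgBr2·OEt2 (1.3 equiv), −78 to −40 °C; 19 (1.3 equiv), −78 to −40 °C; aq. NH4Cl
Reagents that add atoms: none
Why: Bromine–lithium exchange (chosen because this electron-rich bromide exchanges slowly with alkylmagnesium reagents) and transmetalation give an aryl Grignard reagent that adds through the Cram chelate, magnesium bridging the carbonyl and the α-benzyloxy oxygen and attack coming from the side of the α-hydrogen, which gives the 1,2-syn (1S,2S) alcohol; the descriptor at C4 of the upper unit changes from S to R only because bromine is replaced by carbon.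

Step 13
Reactants: 22 the allyl-protected alcohol
Product: 23 5-(benzyloxy)-2-[(2S,3S)-2-(benzyloxy)-3-{4,5-bis(benzyloxy)-2-[(2R,3S,4R)-3,7-bis(benzyloxy)-2-[4-(benzyloxy)phenyl]chroman-4-yl]phenyl}-3-hydroxypropyl]phenol
Conditions: Pd(PPh3)4 (5 mol %), morpholine (5 equiv), THF, rt
Reagents that add atoms: none
Why: Tsuji–Trost deallylation: zerovalent palladium ionises the aryl allyl ether and morpholine traps the allyl unit, leaving the benzyl ethers and the benzylic alcohol untouched.

Step 14
Reactants: 23 the phenol–benzylic alcohol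
Product: 24 (2R,3S)-3,7-bis(benzyloxy)-2-{4,5-bis(benzyloxy)-2-[(2R,3S,4R)-3,7-bis(benzyloxy)-2-[4-(benzyloxy)phenyl]chroman-4-yl]phenyl}chroman
Conditions: PPh3 (1.5 equiv), DIAD (1.5 equiv), THF (0.01 M), 0 °C to rt
Reagents that add atoms: none
Why: Intramolecular Mitsunobu etherification: the phenol displaces the phosphorus-activated benzylic oxygen in a 6-exo-tet SN2 closure with inversion, so the (S)-carbinol becomes C2 (R) of the lower pyran ring, trans to the 3-benzyloxy group.

Step 15
Reactants: 24 the heptabenzyl ether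
Product: 25 (2R,3S,4R)-4-{2-[(2R,3S)-3,7-dihydroxychroman-2-yl]-4,5-dihydroxyphenyl}-2-(4-hydroxyphenyl)chroman-3,7-diol (CNP0275373.1)
Conditions: H2 (1 atm), Pd(OH)2/C, THF/MeOH, rt
Reagents that add atoms: none
Why: Hydrogenolysis cleaves the seven O-benzyl groups under conditions that are standard for benzylated flavan-3-ols and should leave the cyclic benzylic C2–O1 ethers and the C4–aryl bond intact, so no stereocentre is touched.

**Compound list**
1 | 3,4-bis(benzyloxy)benzaldehyde | O=Cc1ccc(OCc2ccccc2)c(OCc2ccccc2)c1 | starting material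
2 | 4,5-bis(benzyloxy)-2-bromobenzaldehyde | O=Cc1cc(OCc2ccccc2)c(OCc2ccccc2)cc1Br | intermediate
3 | 3-(benzyloxy)phenol | Oc1cccc(OCc2ccccc2)c1 | starting material
4 | bromomagnesium 3-(benzyloxy)phenoxide | Br[Mg]Oc1cccc(OCc2ccccc2)c1 | intermediate (not isolated)
5 | 5-(benzyloxy)-2-{[4,5-bis(benzyloxy)-2-bromophenyl](hydroxy)methyl}phenol, racemic | OC(c1ccc(OCc2ccccc2)cc1O)c1cc(OCc2ccccc2)c(OCc2ccccc2)cc1Br | intermediate
6 | 1-(benzyloxy)-4-ethynylbenzene | C#Cc1ccc(OCc2ccccc2)cc1 | starting material
7 | pinacolborane | CC1(C)OBOC1(C)C | starting material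
8 | (E)-2-[4-(benzyloxy)styryl]-4,4,5,5-tetramethyl-1,3,2-dioxaborolane | CC1(C)OB(/C=C/c2ccc(OCc3ccccc3)cc2)OC1(C)C | intermediate
9 | (6E)-3-(benzyloxy)-6-{[4,5-bis(benzyloxy)-2-bromophenyl]methylidene}cyclohexa-2,4-dien-1-one | O=C1C=C(OCc2ccccc2)C=C/C1=C\c1cc(OCc2ccccc2)c(OCc2ccccc2)cc1Br | intermediate (not isolated)
10 | 2-{(2S,3S,4S)-7-(benzyloxy)-2-[4-(benzyloxy)phenyl]-4-[4,5-bis(benzyloxy)-2-bromophenyl]chroman-3-yl}-4,4,5,5-tetramethyl-1,3,2-dioxaborolane | c5ccccc5COc1ccc([C@H]2Oc3cc(OCc5ccccc5)ccc3[C@@H](c3cc(OCc5ccccc5)c(OCc5ccccc5)cc3Br)[C@@H]2B4OC(C)(C)C(C)(C)O4)cc1 | intermediate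
11 | (2R,3S,4S)-7-(benzyloxy)-2-[4-(benzyloxy)phenyl]-4-[4,5-bis(benzyloxy)-2-bromophenyl]chroman-3-ol | c5ccccc5COc1ccc([C@H]2Oc3cc(OCc5ccccc5)ccc3[C@@H](c3cc(OCc5ccccc5)c(OCc5ccccc5)cc3Br)[C@@H]2O)cc1 | intermediate
12 | (2R,3S,4S)-3,7-bis(benzyloxy)-2-[4-(benzyloxy)phenyl]-4-[4,5-bis(benzyloxy)-2-bromophenyl]chroman | c5ccccc5COc1ccc([C@H]2Oc3cc(OCc5ccccc5)ccc3[C@@H](c3cc(OCc5ccccc5)c(OCc5ccccc5)cc3Br)[C@@H]2OCc5ccccc5)cc1 | intermediate
13 | 5-(benzyloxy)-2-iodophenol | Ic1ccc(OCc2ccccc2)cc1O | intermediate
14 | 2-(allyloxy)-4-(benzyloxy)-1-iodobenzene | Ic1ccc(OCc2ccccc2)cc1OCC=C | intermediate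
15 | methyl (S)-oxirane-2-carboxylate | COC(=O)[C@@H]1CO1 | starting material
16 | [2-(allyloxy)-4-(benzyloxy)phenyl]magnesium iodide | I[Mg]c1ccc(OCc2ccccc2)cc1OCC=C | intermediate (not isolated)
17 | methyl (S)-3-[2-(allyloxy)-4-(benzyloxy)phenyl]-2-hydroxypropanoate | C=CCOc1cc(OCc2ccccc2)ccc1C[C@@H](C(=O)OC)O | intermediate
18 | methyl (S)-3-[2-(allyloxy)-4-(benzyloxy)phenyl]-2-(benzyloxy)propanoate | C=CCOc1cc(OCc2ccccc2)ccc1C[C@@H](C(=O)OC)OCc1ccccc1 | intermediate
19 | (S)-3-[2-(allyloxy)-4-(benzyloxy)phenyl]-2-(benzyloxy)propanal | C=CCOc1cc(OCc2ccccc2)ccc1C[C@@H](C=O)OCc1ccccc1 | intermediate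
20 | aryllithium from 12 (lithium in place of bromine) | c5ccccc5COc1ccc([C@H]2Oc3cc(OCc5ccccc5)ccc3[C@@H](c3cc(OCc5ccccc5)c(OCc5ccccc5)cc3[Li])[C@@H]2OCc5ccccc5)cc1 | intermediate (not isolated)
21 | arylmagnesium bromide from 12 (MgBr in place of bromine) | c5ccccc5COc1ccc([C@H]2Oc3cc(OCc5ccccc5)ccc3[C@@H](c3cc(OCc5ccccc5)c(OCc5ccccc5)cc3[Mg]Br)[C@@H]2OCc5ccccc5)cc1 | intermediate (not isolated)
22 | (1S,2S)-3-[2-(allyloxy)-4-(benzyloxy)phenyl]-2-(benzyloxy)-1-{4,5-bis(benzyloxy)-2-[(2R,3S,4R)-3,7-bis(benzyloxy)-2-[4-(benzyloxy)phenyl]chroman-4-yl]phenyl}propan-1-ol | c5ccccc5COc1ccc([C@H]2Oc3cc(OCc5ccccc5)ccc3[C@@H](c3cc(OCc5ccccc5)c(OCc5ccccc5)cc3[C@H](O)[C@@H](OCc5ccccc5)Cc6ccc(OCc5ccccc5)cc6OCC=C)[C@@H]2OCc5ccccc5)cc1 | intermediate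
23 | 5-(benzyloxy)-2-[(2S,3S)-2-(benzyloxy)-3-{4,5-bis(benzyloxy)-2-[(2R,3S,4R)-3,7-bis(benzyloxy)-2-[4-(benzyloxy)phenyl]chroman-4-yl]phenyl}-3-hydroxypropyl]phenol | c5ccccc5COc1ccc([C@H]2Oc3cc(OCc5ccccc5)ccc3[C@@H](c3cc(OCc5ccccc5)c(OCc5ccccc5)cc3[C@H](O)[C@@H](OCc5ccccc5)Cc6ccc(OCc5ccccc5)cc6O)[C@@H]2OCc5ccccc5)cc1 | intermediate
24 | (2R,3S)-3,7-bis(benzyloxy)-2-{4,5-bis(benzyloxy)-2-[(2R,3S,4R)-3,7-bis(benzyloxy)-2-[4-(benzyloxy)phenyl]chroman-4-yl]phenyl}chroman | c5ccccc5COc1ccc([C@H]2Oc3cc(OCc5ccccc5)ccc3[C@@H](c3cc(OCc5ccccc5)c(OCc5ccccc5)cc3[C@H]3Oc4cc(OCc5ccccc5)ccc4C[C@@H]3OCc5ccccc5)[C@@H]2OCc5ccccc5)cc1 | intermediate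
25 | (2R,3S,4R)-4-{2-[(2R,3S)-3,7-dihydroxychroman-2-yl]-4,5-dihydroxyphenyl}-2-(4-hydroxyphenyl)chroman-3,7-diol | Oc1ccc([C@H]2Oc3cc(O)ccc3[C@@H](c3cc(O)c(O)cc3[C@H]3Oc4cc(O)ccc4C[C@@H]3O)[C@@H]2O)cc1 | target

**Step count**
Total: 15 steps. Longest linear sequence: 9 steps (3 → 13 → 14 → 17 → 18 → 19 → 22 → 23 → 24 → 25; the branch from 1 is equally long).

**Steps most likely to fail**

Step 4 (the labelled step). The alkenyl group may migrate from boron to C4 with loss of boron instead of ring closure, the quinone methide may alkylate the electron-rich rings, or the face selectivity may be low. The fallback uses known chemistry, sets out from 5 and 8 and returns at 11; it makes the alkenyl transfer the intended reaction. Boronate 8 is cleaved with NaIO4 and NH4OAc in aqueous acetone to (E)-[4-(benzyloxy)styryl]boronic acid F1, which is turned with ethanol over molecular sieves into diethyl (E)-[4-(benzyloxy)styryl]boronate F2. Under catalysis by a 3,3'-dibromo-BINOL (chiral-biphenol-catalysed conjugate alkenylation of ortho-quinone methides), F2 adds to the quinone methide released from 5 and gives 5-(benzyloxy)-2-[(1S,2E)-1-[4,5-bis(benzyloxy)-2-bromophenyl]-3-[4-(benzyloxy)phenyl]prop-2-en-1-yl]phenol F3, in which C4 is set. Silylation (TBSCl, imidazole) gives the tert-butyldimethylsilyl ether F4. Shi epoxidation of the E-alkene (fructose-derived ketone of the series that attacks the required face, KHSO5, buffered at pH 10) gives the (S,S)-trans-epoxide F5. Bu4NF frees the epoxy phenol F6 (not isolated), and a trace of camphorsulfonic acid brings about 6-endo opening at the 4-benzyloxybenzylic carbon with inversion, so that the trans-epoxide becomes the 2,3-trans flavan-3-ol 11.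

Step 12. The hindered aryl-magnesium may act as a base on the enolisable α-benzyloxy aldehyde (low conversion, α-epimerisation), and chelation may be incomplete (poor facial selectivity at the new carbinol centre). The fallback sets out from 18 and 12 and returns at 22; it replaces the aldehyde addition by acylation and substrate-controlled reduction. Ester 18 is converted (MeNH(OMe)·HCl, i-PrMgCl, THF, −20 °C) to the Weinreb amide F7. Aryllithium 20 from 12 is acylated by F7 to the aryl ketone F8. Reduction with K[s-Bu3BH] in THF at −78 °C under non-chelating Felkin–Anh control (hydride anti to the benzyloxy group) should give the 1,2-syn alcohol 22.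

Step 14. The activated benzylic oxygen sits on an electron-rich, hindered carbon and may ionise before displacement, which would erode the inversion and open an elimination path. The fallback sets out from 23 and returns at 24 and makes no new isolated compound; it uses the ionisation on purpose. Catalytic camphorsulfonic acid in CH2Cl2 at 0 °C ionises the benzylic alcohol, and the phenol captures the benzylic cation through a chair-like transition state with the aryl group and the 3-benzyloxy group both equatorial. This is the known acid-mediated cyclisation of 1,3-diarylpropane-1,2-diol derivatives, which favours the 2,3-trans flavan whatever the carbinol configuration.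

**Further compounds**
F1 | step 4 | (E)-[4-(benzyloxy)styryl]boronic acid | OB(O)/C=C/c1ccc(OCc2ccccc2)cc1
F2 | step 4 | diethyl (E)-[4-(benzyloxy)styryl]boronate | CCOB(OCC)/C=C/c1ccc(OCc2ccccc2)cc1
F3 | step 4 | 5-(benzyloxy)-2-[(1S,2E)-1-[4,5-bis(benzyloxy)-2-bromophenyl]-3-[4-(benzyloxy)phenyl]prop-2-en-1-yl]phenol | Oc1cc(OCc2ccccc2)ccc1[C@@H](c1cc(OCc2ccccc2)c(OCc2ccccc2)cc1Br)/C=C/c1ccc(OCc2ccccc2)cc1
F4 | step 4 | tert-butyldimethylsilyl ether of F3 | CC(C)(C)[Si](C)(C)Oc1cc(OCc2ccccc2)ccc1[C@@H](c1cc(OCc2ccccc2)c(OCc2ccccc2)cc1Br)/C=C/c1ccc(OCc2ccccc2)cc1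
F5 | step 4 | (S,S)-trans-epoxide of F4 | CC(C)(C)[Si](C)(C)Oc1cc(OCc2ccccc2)ccc1[C@@H](c1cc(OCc2ccccc2)c(OCc2ccccc2)cc1Br)[C@@H]1O[C@H]1c1ccc(OCc2ccccc2)cc1
F6 | step 4 | epoxy phenol from F5 (not isolated) | Oc1cc(OCc2ccccc2)ccc1[C@@H](c1cc(OCc2ccccc2)c(OCc2ccccc2)cc1Br)[C@@H]1O[C@H]1c1ccc(OCc2ccccc2)cc1
F7 | step 12 | (S)-3-[2-(allyloxy)-4-(benzyloxy)phenyl]-2-(benzyloxy)-N-methoxy-N-methylpropanamide | C=CCOc1cc(OCc2ccccc2)ccc1C[C@@H](C(=O)N(C)OC)OCc1ccccc1
F8 | step 12 | (S)-3-[2-(allyloxy)-4-(benzyloxy)phenyl]-2-(benzyloxy)-1-{4,5-bis(benzyloxy)-2-[(2R,3S,4R)-3,7-bis(benzyloxy)-2-[4-(benzyloxy)phenyl]chroman-4-yl]phenyl}propan-1-one | c5ccccc5COc1ccc([C@H]2Oc3cc(OCc5ccccc5)ccc3[C@@H](c3cc(OCc5ccccc5)c(OCc5ccccc5)cc3C(=O)[C@@H](OCc5ccccc5)Cc6ccc(OCc5ccccc5)cc6OCC=C)[C@@H]2OCc5ccccc5)cc1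
F0 | step 14 | none | none
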